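Compounds are numbered 1–23 in the order in which they first appear in the steps, and these numbers are used from here on. Ar–O stands for the [7-methoxy-4-oxo-2-(2-phenylethyl)-4H-chromen-6-yl]oxy group. Positions C4a, C5–C8 and C8a always refer to the tetrahydrochromone half of the target.

## Analysis of the target

Target 23 is an unsymmetrical dimer of two 2-(2-phenylethyl)chromones. The phenolic oxygen at C6 of an aromatic 7-methoxychromone is bonded to C8 of a 5,6,7,8-tetrahydrochromone, whose carbocycle carries free hydroxyl groups at C5, C6 and C7. The four contiguous stereocentres are 5S,6R,7S,8S, which means C5–O/C6–O trans, C6–O/C7–O trans and C7–O/C8–O cis. The C5 hydroxyl and the C8 aryloxy group therefore lie on the same face, 1,4 to each other.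

The saturated ring is kept from aromatising only by its substituents. Loss of water or of the phenol leads towards a chromone, C5–O can ionise with help from O1 through the C4a=C8a bond, and H8 is the γ-hydrogen of a vinylogous ester. Strong acid, strong base and heat must therefore be avoided once the ring exists, and both 4-pyranone rings are open to hard nucleophiles.

The hard points are two. The secondary aryl ether at C8 sits between the pyranone and an oxygenated carbon and is a poor site for displacement by a hindered phenol. And four stereocentres must be set on a ring that offers no carbonyl group for enolate chemistry.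

The plan rests on one feature: C5 and C8 are the two sp3 carbons that flank the tetrasubstituted C4a=C8a bond, and their oxygens are cis. This is the pattern a (1E,3E)-1,4-dioxygenated butadiene leaves when it adds across the C5=C6 bond of a monocyclic 4-pyranone. The C6=C7 alkene that remains lies exactly where the trans-diol is needed.

## Retrosynthetic reasoning

**23 to 22.** The C6–OH bond is cut first. A 6,7-trans-diol with C7–O on the face of the C5 and C8 oxygens is what anti opening at C6 of the all-cis epoxy alcohol 22 gives. Cutting at C6 and not at C7 keeps the oxygen that is cis to its neighbours as the epoxide oxygen. The forward hydrolysis has to attack the epoxide carbon remote from the aryloxy-bearing C8.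

**22 to 21.** Both epoxide C–O bonds are removed to give allylic alcohol 21. The C5 hydroxyl is allylic to C6=C7, so a metal-bound peroxide can be delivered from its own face, and no other reagent control is needed for C6 and C7.

**21 to 20.** The hydroxyl is masked as the tert-butyldimethylsilyl ether 20, because the oxygen at C5 has to enter as a silyl dienol ether. Only a mild, buffered desilylation is then needed in the forward direction.

**20 to 8 and 18 (through 19).** The C4a–C5 and C8–C8a bonds are cut together, which opens the carbocycle to sulfinylpyranone 8 and diene 18. This is the only cut that removes the ring and both allylic stereocentres at once and leaves the pyranone intact. It also takes the aryl ether back to an enol ether, so no substitution at C8 is ever required. The forward cycloaddition has to achieve four things: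
- bond the aryloxy terminus of 18 to C6 of 8;
- use one face of 8, with the pyranone ring endo;
- keep the E,E geometry of 18, so that the oxygens end up cis;
- lose the sulfur from adduct 19 as a sulfenic acid together with H8a, not H5.

**18 to 13, 14 and 16.** The Si–O–C bond of the silyl enol ether is cut to dienylboronate 17, the new alkene of 17 to aldehyde 15 and the boron reagent 16, and the aryl enol ether of 15 to phenol 13 and propiolaldehyde 14. The obvious alternative, soft enolisation of a 4-aryloxybut-2-enal, is deliberately not used. γ-Deprotonation of an (E)-enal with a γ-oxygen tends to place that oxygen cis on the new double bond. The resulting (1E,3Z)-diene cannot reach the s-cis conformation, and would give trans C5/C8 if it reacted at all. In the sequence chosen each double bond has its own control: the push–pull enal 15 equilibrates to E, the olefination to 17 is E-selective, and the C–O coupling to 18 retains alkene geometry.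

**13 to 9 and 4.** The pyranone ring of the aromatic half is opened at O1–C2 and C3–C4 to a β-diketone 11 and then to the acetophenone 10 and ester 4. The free 5'-hydroxyl of 9 is carried as a methoxymethyl ether, which falls off in the acid that closes the ring (through 12).

**8 to 1, 2, 4 and 6.** The pyranone of 8 is opened at O1–C6 to the formyl triketone 7. The formyl carbon comes from 6, the terminal acyl group of diketosulfoxide 5 from 4, and the acetonyl unit of 3 from 2. The sulfur stereocentre is bought with 1 and is never touched.

## Alternatives that were turned down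

**Alternative 1: two-directional carbonylative alkynylation.**
- Disconnection: both pyranone rings are cut at C3–C4 and C4–C4a and taken back to acyl alkynes.
- Forward key step: bis-iodide A2 is coupled twice with alkyne A3 under palladium–copper catalysis and carbonylative conditions to give bis-ynone A1. Later desilylation and oxa-Michael closure would form the two heterocycles.
- For: the two identical 2-(2-phenylethyl)pyranone units are made in one operation from one alkyne, by a fully precedented reaction. On precedent and on avoiding an acid-labile bis-enol ether it is stronger than the chosen route.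
- Against: the key step closes no ring and sets no stereocentre. The aryl ether at C8 and the centres at C6 and C7 must already be present in A2, so the real difficulty is only moved upstream. In A1 and A2, C8 is α to a ketone and carries the aryloxy group, so it can epimerise and eliminate. C5 is still a vinylic CH, and its oxygen would have to be added late, by a reversible conjugate addition, trans to C6–O.
- Comparison: the chosen route gives the carbocycle, two C–C bonds and the C5/C8 pair in one step with the pyranone already in place, and never has a carbonyl group on the carbocycle.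

**Alternative 2: amine-catalysed aldol closing C5–C6.**
- Disconnection: the C5–C6 bond.
- Forward key step: a chiral secondary amine converts the C7 ketone of racemic keto aldehyde A5 into its C6 enamine, which adds to the C5 aldehyde to give A4 while C8 epimerises.
- For: it is convergent, the ether is made early by simple displacement next to a ketone, and it is catalytic in the chiral controller. It forms the ring and two stereocentres, and it avoids any untested cycloaddition. On these points it is at least as strong as the chosen route.
- Against: three separate things must go right at once. The enamine must form towards C6 and not C8. The equilibrating C8 centre must settle in the configuration the target needs. And A4, a β-hydroxy ketone with an acidic C6–H, must not dehydrate, after which aromatisation to a phenol is downhill. The C7 ketone must then still be reduced cis to C8–O and trans to C6–O under substrate control.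
- Comparison: in the chosen route C5 and C8 are fixed together by a suprafacial addition, and C6 and C7 follow from one directed epoxidation.

**Alternative 3: Ferrier carbocyclisation of a 4-O-aryl sugar.**
- Disconnection: the C4a–C5 bond, which is C6–C1 of the sugar.
- Forward key step: a catalytic divalent mercury salt in aqueous medium unmasks the enol ether of hex-5-enopyranoside A7. The C6 enolate adds to the C1 aldehyde, and elimination of the new hydroxyl gives cyclohexenone A6.
- For: C6, C7 and C8, including the aryl ether, come from the chiral pool with certainty, and every reaction is known. On security of absolute configuration and on precedent it is stronger than the chosen route.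
- Against: A7 needs a rare altro configuration carrying a 4-O-aryl group, and that group must itself be installed by displacement with the hindered phenol 13, the very reaction the target makes difficult. A6 still lacks the pyranone and the C5 oxygen. C8 in A6 is α to a ketone during all later base chemistry. The benzyl ethers must finally be removed in the presence of allylic-type C–O bonds. The step count would be roughly double.
- Comparison: the chosen route offers brevity (12 steps) and builds the ring, two skeletal bonds and two stereocentres in a single operation.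

Key step: step 9

Assumption: 9, 14 (freshly distilled or as a commercial solution), 16 and tert-butyldimethylsilanol are taken as commercially available.

## Route

**Step 1**
Reactants: 1 (R)-methyl p-tolyl sulfoxide; 2 ethyl acetate
Product: 3 (R)-1-(p-tolylsulfinyl)propan-2-one
Conditions: LiN(i-Pr)2, THF, −78 °C (1 in twofold excess); then 2, −78 to 0 °C; aq. NH4Cl
Reagents that add atoms: none
Why: Claisen-type acylation of the α-sulfinyl carbanion by the ester; the acidic β-keto sulfoxide consumes a second equivalent of carbanion, hence the excess, and the sulfur stereocentre is not involved.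

**Step 2**
Reactants: 3 (R)-1-(p-tolylsulfinyl)propan-2-one; 4 ethyl 3-phenylpropanoate
Product: 5 (R)-6-phenyl-1-(p-tolylsulfinyl)hexane-2,4-dione
Conditions: LiN(i-Pr)2 (2.1 equiv. per 3), THF, −78 to 0 °C; then 4 (0.5 equiv.), 0 °C; aq. NH4Cl
Reagents that add atoms: none
Why: Hauser-type dianion acylation: the second deprotonation takes place at the methyl group and the resulting α,α'-dianion reacts with the ester only at this less stabilised terminal carbon, so the regiochemistry is unambiguous.

**Step 3**
Reactants: 5 (R)-6-phenyl-1-(p-tolylsulfinyl)hexane-2,4-dione; 6 ethyl formate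
Product: 8 (S)-2-(2-phenylethyl)-5-(p-tolylsulfinyl)-4H-pyran-4-one, via formyl triketone 7 (not isolated)
Conditions: NaH, THF, 0 °C; 6, 0 °C to rt; AcOH; then p-TsOH·H2O (cat.), CH2Cl2, rt
Reagents that add atoms: none
Why: Claisen formylation of the dianion of 5 at the sulfinyl-bearing carbon (the last-formed and most nucleophilic site, and also the site that gives the most stable product dianion), followed by acid-catalysed cyclodehydration of the 1,3,5-tricarbonyl system, for which only one six-membered closure exists; HCl is avoided because it racemises sulfoxides, and the descriptor at sulfur changes from R to S only because the carbon substituent gains priority.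

**Step 4**
Reactants: 9 2',5'-dihydroxy-4'-methoxyacetophenone
Product: 10 2'-hydroxy-4'-methoxy-5'-(methoxymethoxy)acetophenone
Conditions: MOMCl, i-Pr2NEt, CH2Cl2, 0 °C to rt
Reagents that add atoms: chloromethyl methyl ether, COCCl
Why: Williamson-type O-alkylation; the 2'-hydroxyl is hydrogen-bonded to the acetyl group and much less nucleophilic, so one equivalent of reagent should go to the 5'-hydroxyl.

**Step 5**
Reactants: 10 2'-hydroxy-4'-methoxy-5'-(methoxymethoxy)acetophenone; 4 ethyl 3-phenylpropanoate
Product: 13 6-hydroxy-7-methoxy-2-(2-phenylethyl)-4H-chromen-4-one, via β-diketone 11 (not isolated), via MOM-protected chromone 12 (not isolated)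
Conditions: NaH, THF, reflux; then conc. HCl, MeOH, reflux
Reagents that add atoms: none
Why: crossed Claisen condensation of the acetophenone enolate with the ester, then acid-catalysed cyclodehydration of the o-hydroxyaryl β-diketone to the chromone; the same acid cleaves the methoxymethyl acetal, so no separate deprotection is needed.

**Step 6**
Reactants: 13 6-hydroxy-7-methoxy-2-(2-phenylethyl)-4H-chromen-4-one; 14 propiolaldehyde
Product: 15 (E)-3-(Ar–O)prop-2-enal
Conditions: N-methylmorpholine (10 mol %), CH2Cl2, 0 °C to rt
Reagents that add atoms: none
Why: amine-catalysed conjugate addition of the phenol to the ynal; the push–pull β-aryloxy enal equilibrates under the amine to the E isomer, which fixes the geometry of the future aryl enol ether.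

**Step 7**
Reactants: 15 (E)-3-(Ar–O)prop-2-enal; 16 bis(pinacolboryl)methane
Product: 17 (1E,3E)-1-(Ar–O)-4-(pinacolboryl)buta-1,3-diene
Conditions: 16, lithium 2,2,6,6-tetramethylpiperidide, THF, 0 °C; then 15, −78 °C to rt
Reagents that add atoms: none
Why: boron–Wittig olefination: the α-boryl carbanion adds 1,2 to the aldehyde and syn elimination of the boron–oxygen unit gives the E-alkenylboronate; the aldehyde is far more electrophilic than either vinylogous ester carbonyl, and the aryloxy alkene is not touched.

**Step 8**
Reactants: 17 (1E,3E)-1-(Ar–O)-4-(pinacolboryl)buta-1,3-diene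
Product: 18 (1E,3E)-1-(Ar–O)-4-(tert-butyldimethylsilyloxy)buta-1,3-diene
Conditions: t-BuMe2SiOH, Cu(OAc)2 (20 mol %), pyridine, 4 Å MS, O2 (1 atm), CH2Cl2, rt
Reagents that add atoms: tert-butyldimethylsilanol, CC(C)(C)[Si](C)(C)O
Why: Chan–Lam-type oxidative C–O coupling of an alkenylboronate with a silanol; transmetalation to copper and C–O reductive elimination both retain alkene geometry, so the E-boronate becomes the E-silyl enol ether without any enolisation step that could scramble either double bond.

**Step 9**
Reactants: 18 (1E,3E)-1-(Ar–O)-4-(tert-butyldimethylsilyloxy)buta-1,3-diene; 8 (S)-2-(2-phenylethyl)-5-(p-tolylsulfinyl)-4H-pyran-4-one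
Product: 20 (5R,8S)-5-(tert-butyldimethylsilyloxy)-8-(Ar–O)-2-(2-phenylethyl)-5,8-dihydro-4H-chromen-4-one, via sulfinyl cycloadduct 19 (not isolated)
Conditions: ZnBr2 (1.5 equiv.), 18 (1.5 equiv.), CH2Cl2, −20 °C to rt; aq. NaHCO3; then PhMe, 40 °C
Reagents that add atoms: none
Why: Proposed new method: ZnBr2 bridges the sulfinyl and C4 carbonyl oxygens of 8, which lowers the LUMO of the C5=C6 bond and holds the p-tolyl group over one face, and diene 18 then adds in a concerted, asynchronous, suprafacial [4+2] cycloaddition in which its aryloxy-bearing terminus (made the more nucleophilic by the silyloxy donor at the far end) bonds to the β-carbon C6 of the pyranone (future C8a) and its silyloxy-bearing terminus to C5 (future C4a). The closest known reaction type is the ZnBr2-promoted Diels–Alder addition of enantiopure sulfinylquinones and 2-sulfinyl enones to 1-oxygenated dienes with loss of a sulfenic acid from the adduct; a 4-pyranone has not been used as the sulfinyl dienophile. The six-membered carbocycle closes by intermolecular [4π+2π] cycloaddition, the bonds C4a–C5 and C8–C8a forming on one face of each partner. C5 and C8 are set together: their cis relation follows from the E,E geometry of 18, and their absolute configuration from attack on the face of 8 opposite the p-tolyl group combined with the endo orientation (pyranone ring under the diene), which for the (S)-sulfoxide puts both oxygens on the required face, while the centres at C4a and C8a of 19 are transient. Adduct 19 then loses p-toluenesulfenic acid by thermal syn-elimination of the C4a sulfoxide with the cis hydrogen at C8a, which restores the pyranone and removes the auxiliary without trace. The step needs regioselectivity, facial and endo selectivity, and elimination towards C8a instead of towards the allylic hydrogen at C5, which is also syn to sulfur; the first rests on the donor ranking silyloxy over aryloxy, the second and third on the zinc chelate, and the last on the gain of the fully conjugated pyranone and on the allylic strain that a C4a=C5 bond would set up between the silyloxy group and the C4 carbonyl.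

**Step 10**
Reactants: 20 (5R,8S)-5-(tert-butyldimethylsilyloxy)-8-(Ar–O)-2-(2-phenylethyl)-5,8-dihydro-4H-chromen-4-one
Product: 21 (5R,8S)-5-hydroxy-8-(Ar–O)-2-(2-phenylethyl)-5,8-dihydro-4H-chromen-4-one
Conditions: Bu4NF, AcOH (1:1), THF, 0 °C
Reagents that add atoms: none
Why: fluoride-induced cleavage of the silyl ether; buffering with acetic acid keeps the medium near neutral, so that neither deprotonation at C8 nor ionisation at C5 can start the elimination to an aromatic chromone.

**Step 11**
Reactants: 21 (5R,8S)-5-hydroxy-8-(Ar–O)-2-(2-phenylethyl)-5,8-dihydro-4H-chromen-4-one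
Product: 22 (5S,6S,7S,8S)-6,7-epoxy-5-hydroxy-8-(Ar–O)-2-(2-phenylethyl)-5,6,7,8-tetrahydro-4H-chromen-4-one (epoxide oxygen cis to the C5 hydroxyl and to the C8 aryloxy group)
Conditions: VO(acac)2 (5 mol %), t-BuOOH, CH2Cl2, 0 °C to rt
Reagents that add atoms: tert-butyl hydroperoxide, CC(C)(C)OO
Why: vanadium-catalysed hydroxyl-directed epoxidation of a cyclic allylic alcohol: the vanadium alkoxide of the C5 hydroxyl carries the alkyl peroxide and delivers oxygen to C6=C7 from its own face, which sets C6 and C7 and overrides the steric preference for the face away from the aryloxy group.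

**Step 12**
Reactants: 22 (5S,6S,7S,8S)-6,7-epoxy-5-hydroxy-8-(Ar–O)-2-(2-phenylethyl)-5,6,7,8-tetrahydro-4H-chromen-4-one
Product: 23 (5S,6R,7S,8S)-5,6,7-trihydroxy-8-(Ar–O)-2-(2-phenylethyl)-5,6,7,8-tetrahydro-4H-chromen-4-one (target)
Conditions: HClO4 (cat.), THF/H2O, 0 °C to rt
Reagents that add atoms: water, O
Why: acid-catalysed anti (trans-diaxial) opening of the epoxide with inversion at C6; attack at C6 is expected because C7 lies next to the more electron-withdrawing aryloxy-bearing carbon, and because opening at C6 keeps the aryloxy group pseudoequatorial and puts the C5 hydroxyl pseudoaxial, syn to the departing oxygen and able to hydrogen-bond to it. A Brønsted acid is used and chelating Lewis acids are avoided, since a metal bridging the C5 hydroxyl and the epoxide would steer the nucleophile to C7.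

## Compound list

1 | (R)-methyl p-tolyl sulfoxide | C[S@@](=O)c1ccc(C)cc1 | starting material
2 | ethyl acetate | CCOC(C)=O | starting material
3 | (R)-1-(p-tolylsulfinyl)propan-2-one | CC(=O)C[S@@](=O)c1ccc(C)cc1 | intermediate
4 | ethyl 3-phenylpropanoate | CCOC(=O)CCc1ccccc1 | starting material
5 | (R)-6-phenyl-1-(p-tolylsulfinyl)hexane-2,4-dione | O=C(CCc1ccccc1)CC(=O)C[S@@](=O)c1ccc(C)cc1 | intermediate
6 | ethyl formate | CCOC=O | starting material
7 | formyl triketone, drawn as its hydroxymethylene enol: (S)-1-hydroxy-7-phenyl-2-(p-tolylsulfinyl)hept-1-ene-3,5-dione (enol geometry not defined) | O=C(CCc1ccccc1)CC(=O)C(=CO)[S@@](=O)c1ccc(C)cc1 | intermediate (not isolated)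
8 | (S)-2-(2-phenylethyl)-5-(p-tolylsulfinyl)-4H-pyran-4-one | O=c1cc(CCc2ccccc2)occ1[S@@](=O)c1ccc(C)cc1 | intermediate
9 | 2',5'-dihydroxy-4'-methoxyacetophenone | CC(=O)c1cc(O)c(OC)cc1O | starting material
10 | 2'-hydroxy-4'-methoxy-5'-(methoxymethoxy)acetophenone | CC(=O)c1cc(OCOC)c(OC)cc1O | intermediate
11 | 1-[2-hydroxy-4-methoxy-5-(methoxymethoxy)phenyl]-5-phenylpentane-1,3-dione | O=C(CCc1ccccc1)CC(=O)c1cc(OCOC)c(OC)cc1O | intermediate (not isolated)
12 | 7-methoxy-6-(methoxymethoxy)-2-(2-phenylethyl)-4H-chromen-4-one | COCOc1cc2c(=O)cc(CCc3ccccc3)oc2cc1OC | intermediate (not isolated)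
13 | 6-hydroxy-7-methoxy-2-(2-phenylethyl)-4H-chromen-4-one | COc1cc2oc(CCc3ccccc3)cc(=O)c2cc1O | intermediate
14 | propiolaldehyde (prop-2-ynal) | C#CC=O | starting material
15 | (E)-3-{[7-methoxy-4-oxo-2-(2-phenylethyl)-4H-chromen-6-yl]oxy}prop-2-enal | COc1cc2oc(CCc3ccccc3)cc(=O)c2cc1O/C=C/C=O | intermediate
16 | bis(pinacolboryl)methane, 2,2'-methylenebis(4,4,5,5-tetramethyl-1,3,2-dioxaborolane) | CC1(C)OB(CB2OC(C)(C)C(C)(C)O2)OC1(C)C | starting material
17 | 7-methoxy-2-(2-phenylethyl)-6-{[(1E,3E)-4-(4,4,5,5-tetramethyl-1,3,2-dioxaborolan-2-yl)buta-1,3-dien-1-yl]oxy}-4H-chromen-4-one | COc1cc2oc(CCc3ccccc3)cc(=O)c2cc1O/C=C/C=C/B1OC(C)(C)C(C)(C)O1 | intermediate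
18 | 6-{[(1E,3E)-4-(tert-butyldimethylsilyloxy)buta-1,3-dien-1-yl]oxy}-7-methoxy-2-(2-phenylethyl)-4H-chromen-4-one | COc1cc2oc(CCc3ccccc3)cc(=O)c2cc1O/C=C/C=C/O[Si](C)(C)C(C)(C)C | intermediate
19 | sulfinyl cycloadduct: cis-fused 5-(tert-butyldimethylsilyloxy)-8-(Ar–O)-2-(2-phenylethyl)-4a-[(S)-p-tolylsulfinyl]-4a,5,8,8a-tetrahydro-4H-chromen-4-one, with sulfur and H8a on one face and the C5 and C8 oxygens on the other | COc1cc2oc(CCc3ccccc3)cc(=O)c2cc1O[C@H]1C=C[C@@H](O[Si](C)(C)C(C)(C)C)[C@@]2([S@@](=O)c3ccc(C)cc3)C(=O)C=C(CCc3ccccc3)O[C@@H]12 | intermediate (not isolated)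
20 | (5R,8S)-5-(tert-butyldimethylsilyloxy)-8-{[7-methoxy-4-oxo-2-(2-phenylethyl)-4H-chromen-6-yl]oxy}-2-(2-phenylethyl)-5,8-dihydro-4H-chromen-4-one | COc1cc2oc(CCc3ccccc3)cc(=O)c2cc1O[C@@H]1c2oc(CCc3ccccc3)cc(=O)c2[C@H](O[Si](C)(C)C(C)(C)C)C=C1 | intermediate
21 | (5R,8S)-5-hydroxy-8-{[7-methoxy-4-oxo-2-(2-phenylethyl)-4H-chromen-6-yl]oxy}-2-(2-phenylethyl)-5,8-dihydro-4H-chromen-4-one | COc1cc2oc(CCc3ccccc3)cc(=O)c2cc1O[C@@H]1c2oc(CCc3ccccc3)cc(=O)c2[C@H](O)C=C1 | intermediate
22 | (5S,6S,7S,8S)-6,7-epoxy-5-hydroxy-8-{[7-methoxy-4-oxo-2-(2-phenylethyl)-4H-chromen-6-yl]oxy}-2-(2-phenylethyl)-5,6,7,8-tetrahydro-4H-chromen-4-one | COc1cc2oc(CCc3ccccc3)cc(=O)c2cc1O[C@@H]1c2oc(CCc3ccccc3)cc(=O)c2[C@H](O)[C@@H]3O[C@H]13 | intermediate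
23 | (5S,6R,7S,8S)-5,6,7-trihydroxy-8-{[7-methoxy-4-oxo-2-(2-phenylethyl)-4H-chromen-6-yl]oxy}-2-(2-phenylethyl)-5,6,7,8-tetrahydro-4H-chromen-4-one | COc1cc2oc(CCc3ccccc3)cc(=O)c2cc1O[C@@H]1c2oc(CCc3ccccc3)cc(=O)c2[C@H](O)[C@@H](O)[C@@H]1O | target

## Step count and least certain steps

Total: 12 steps. Longest linear sequence: 9 steps (steps 4 to 12, from 9). The dienophile arm (steps 1 to 3) joins at step 9.

**Step 9 (key step).** Three things are most likely to go wrong:
- Reactivity: the C5=C6 bond of 8 is part of a vinylogous ester and may react too slowly even as the zinc chelate, so that Lewis-acid-induced desilylation or ionic addition of the acid-labile bis-enol ether 18 outruns cycloaddition.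
- Elimination direction: sulfenic acid may be lost with the allylic hydrogen at C5 and not with H8a. That gives a silyl dienol ether, which would aromatise by loss of the phenol.
- Regiochemistry: the two oxygen donors of 18 differ little, so some of the regioisomer may form.

If only the facial sense is opposite to the chelate model, the antipode of 1 is used and nothing else changes.

Fallback with known reactions, setting out from 4 and 18 and returning at 20: the sulfinyl group is replaced by an ester, since 3-alkoxycarbonyl-4-pyranones and -chromones are established dienophiles towards oxygenated dienes. The dianion of allyl acetoacetate is acylated with 4 to give allyl 3,5-dioxo-7-phenylheptanoate F1. Formylation of the dianion of F1 and acid cyclodehydration, as in step 3, give allyl 4-oxo-6-(2-phenylethyl)-4H-pyran-3-carboxylate F2. Diels–Alder addition of 18 to F2 (thermal or with ZnBr2) gives the racemic cis-fused β-keto allyl ester F3. Pd(OAc)2/PPh3 in MeCN then effects decarboxylation and dehydrogenation through the palladium enolate (Tsuji conditions), which restores C4a=C8a and gives 20 together with its mirror image F4. The enantiomers are separated by chromatography on a chiral stationary phase and 20 continues in step 10. This answers the reactivity problem, at the cost of a resolution. The hydrogen choice between C8a and C5 remains in the palladium step.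

**Step 12 (epoxide opening).** The risk is poor regioselectivity. C6 and C7 are each flanked by an oxygenated carbon, and water may attack C7, which gives the 6,7-diol of the wrong sense. Acid may also epimerise or eliminate at C5.

Fallback, setting out from 20 and returning at 23: dimethyldioxirane in acetone epoxidises the silyl ether 20 on the face away from both the silyloxy and the aryloxy group, giving the anti-epoxide F5. In F5 the demand is reversed: anti opening by water at C7 gives the silyl-protected triol F6 with the correct 6,7-trans-diol, and buffered fluoride as in step 10 gives 23. If one epoxide carbon is intrinsically preferred in both series, one of the two epoxides leads to the target. This fallback also avoids the free dihydro alcohol 21.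

**Step 8 (copper-mediated silanol coupling).** The risk is oxidative homocoupling or protodeboronation of the electron-rich dienylboronate 17, or silyl loss from 18 under the aerobic copper conditions.

Fallback, setting out from 17 and returning at 18: oxidation of the C–B bond with NaBO3 in THF/H2O gives (E)-4-(Ar–O)but-3-enal F7. Soft enolisation of F7 (t-BuMe2SiOTf, Et3N, CH2Cl2, −78 °C) removes an α-hydrogen and leaves the aryloxy alkene untouched, giving 18. Here only the geometry of the silyloxy alkene is open. A diene that is Z at that end cannot reach the s-cis conformation, so a mixture costs material but not stereochemical integrity in step 9.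

**Step 11 (directed epoxidation).** The risk is loss of facial selectivity, because the face of the C5 hydroxyl is also the face of the bulky aryloxy group. The vanadium Lewis acid may also promote dehydration of 21 to an aromatic chromone.

Fallback, setting out from 21 and returning at 22: N-bromosuccinimide in wet THF forms the bromonium ion on the open face, and water enters anti, from the face of the two substituents. This gives the regioisomeric trans-bromohydrins F8 and F9. K2CO3 in MeOH at 0 °C closes both to the same epoxide 22, so the facial outcome rests on steric approach of the electrophile and not on hydroxyl direction.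

## Further compounds

F1 | step 9 | allyl 3,5-dioxo-7-phenylheptanoate | C=CCOC(=O)CC(=O)CC(=O)CCc1ccccc1
F2 | step 9 | allyl 4-oxo-6-(2-phenylethyl)-4H-pyran-3-carboxylate | C=CCOC(=O)c1coc(CCc2ccccc2)cc1=O
F3 | step 9 | racemic cis-fused allyl 5-(tert-butyldimethylsilyloxy)-8-(Ar–O)-4-oxo-2-(2-phenylethyl)-5,8-dihydro-4H-chromene-4a(8aH)-carboxylate (one enantiomer drawn; ester and H8a cis, C5 and C8 oxygens cis to each other) | COc1cc2oc(CCc3ccccc3)cc(=O)c2cc1O[C@H]1C=C[C@@H](O[Si](C)(C)C(C)(C)C)[C@@]2(C(=O)OCC=C)C(=O)C=C(CCc3ccccc3)O[C@@H]12
F4 | step 9 | (5S,8R)-5-(tert-butyldimethylsilyloxy)-8-(Ar–O)-2-(2-phenylethyl)-5,8-dihydro-4H-chromen-4-one (mirror image of 20) | COc1cc2oc(CCc3ccccc3)cc(=O)c2cc1O[C@H]1c2oc(CCc3ccccc3)cc(=O)c2[C@@H](O[Si](C)(C)C(C)(C)C)C=C1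
F5 | step 12 | 6,7-epoxy-5-(tert-butyldimethylsilyloxy)-8-(Ar–O)-2-(2-phenylethyl)-5,6,7,8-tetrahydro-4H-chromen-4-one, epoxide oxygen trans to the C5 and C8 oxygens | COc1cc2oc(CCc3ccccc3)cc(=O)c2cc1O[C@@H]1c2oc(CCc3ccccc3)cc(=O)c2[C@H](O[Si](C)(C)C(C)(C)C)[C@H]3O[C@@H]13
F6 | step 12 | 5-O-(tert-butyldimethylsilyl) ether of 23 | COc1cc2oc(CCc3ccccc3)cc(=O)c2cc1O[C@@H]1c2oc(CCc3ccccc3)cc(=O)c2[C@H](O[Si](C)(C)C(C)(C)C)[C@@H](O)[C@@H]1O
F7 | step 8 | (E)-4-{[7-methoxy-4-oxo-2-(2-phenylethyl)-4H-chromen-6-yl]oxy}but-3-enal | COc1cc2oc(CCc3ccccc3)cc(=O)c2cc1O/C=C/CC=O
F8 | step 11 | 7-bromo-5,6-dihydroxy-8-(Ar–O)-2-(2-phenylethyl)-5,6,7,8-tetrahydro-4H-chromen-4-one, C6 hydroxyl cis and bromine trans to the C5 and C8 oxygens | COc1cc2oc(CCc3ccccc3)cc(=O)c2cc1O[C@@H]1c2oc(CCc3ccccc3)cc(=O)c2[C@H](O)[C@H](O)[C@H]1Br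
F9 | step 11 | 6-bromo-5,7-dihydroxy-8-(Ar–O)-2-(2-phenylethyl)-5,6,7,8-tetrahydro-4H-chromen-4-one, C7 hydroxyl cis and bromine trans to the C5 and C8 oxygens | COc1cc2oc(CCc3ccccc3)cc(=O)c2cc1O[C@@H]1c2oc(CCc3ccccc3)cc(=O)c2[C@H](O)[C@@H](Br)[C@@H]1O
A1 | alternative 1 | bis-ynone | COc1cc(O[Si](C)(C)C(C)(C)C)c(C(=O)C#CCCc2ccccc2)cc1O[C@@H]1C(=O)C(C(=O)C#CCCc2ccccc2)=C[C@@H](O[Si](C)(C)C(C)(C)C)[C@@H]1O[Si](C)(C)C(C)(C)C(C)C
A2 | alternative 1 | bis-iodide (aryl iodide and α-iodoenone) | COc1cc(O[Si](C)(C)C(C)(C)C)c(I)cc1O[C@@H]1C(=O)C(I)=C[C@@H](O[Si](C)(C)C(C)(C)C)[C@@H]1O[Si](C)(C)C(C)(C)C(C)C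
A3 | alternative 1 | 4-phenylbut-1-yne | C#CCCc1ccccc1
A4 | alternative 2 | 7-oxo aldol product with 6-O-silyl ether | COc1cc2oc(CCc3ccccc3)cc(=O)c2cc1O[C@@H]1c2oc(CCc3ccccc3)cc(=O)c2[C@H](O)[C@@H](O[Si](C)(C)C(C)(C)C)C1=O
A5 | alternative 2 | keto aldehyde, racemic at the aryloxy carbon | COc1cc2oc(CCc3ccccc3)cc(=O)c2cc1OC(C(=O)CO[Si](C)(C)C(C)(C)C)c1oc(CCc2ccccc2)cc(=O)c1C=O
A6 | alternative 3 | 6-aryloxy-4,5-bis(benzyloxy)cyclohex-2-enone | COc1cc2oc(CCc3ccccc3)cc(=O)c2cc1O[C@@H]1C(=O)C=C[C@@H](OCc2ccccc2)[C@@H]1OCc1ccccc1
A7 | alternative 3 | methyl 4-O-aryl-2,3-di-O-benzyl-6-deoxyhex-5-enopyranoside of altro origin (α-anomer drawn) | CO[C@H]1OC(=C)[C@@H](Oc2cc3c(=O)cc(CCc4ccccc4)oc3cc2OC)[C@@H](OCc2ccccc2)[C@@H]1OCc1ccccc1
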